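**Retrosynthetic overview**
1. Target 16 ⇐ tricyclic β-lactone 15: one acid treatment cleaves both tert-butyl esters and opens the lactone (E1) to the C3=C4 acid, so no base ever touches the epimerisable C2 centre.
2. 15 ⇐ carbene-generated homoenolate of enal 13 (its ester-bearing β-carbon is a reversed-polarity nucleophile) + quinone methide aldehyde 14: C1–C2 bond first (sets C1 and C2, 1,2-cis), then C3–C4 aldol, then lactonisation.
3. 14 ⇐ phthalan acetal 11, which masks both the benzhydryl leaving group and the ring A aldehyde and is opened in the flask by fluoride.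
4. 11 ⇐ phenol 6 + tert-butyl bromoacetate 7 + aldehyde 2 (Z-enol ether by aldol/elimination); 6 ⇐ aryllithium from 6-bromovanillin acetal 4 + aldehyde 2.
5. Ring order: ring A is bought; a temporary phthalan ring (step 3); carbocyclic ring B and the four-membered lactone together in step 7; the lactone is opened in step 8.

The enantiomer of the aminoindanol triazolium is chosen to give the (1R,2R) series; the two antipodes are equally available.

**Step 1**
Reactants: 1 vanillin
Product: 2 4-(tert-butyldimethylsilyloxy)-3-methoxybenzaldehyde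
Conditions: TBSCl, imidazole, DMF, rt
Reagents that add atoms: tert-butyldimethylsilyl chloride, CC(C)(C)[Si](C)(C)Cl
Why: Standard phenol silylation (silyl ether formation); the silyl group later serves as the fluoride trigger.

**Step 2**
Reactants: 3 6-bromovanillin
Product: 4 5-bromo-4-(dimethoxymethyl)-2-methoxyphenol
Conditions: HC(OMe)3, MeOH, TsOH·H2O (1 mol%), rt; Et3N quench
Reagents that add atoms: trimethyl orthoformate, COC(OC)OC
Why: Acid-catalysed acetalisation masks the aldehyde (future C4) against the organolithium of step 3.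

**Step 3**
Reactants: 4 5-bromo-4-(dimethoxymethyl)-2-methoxyphenol; 2 4-(tert-butyldimethylsilyloxy)-3-methoxybenzaldehyde
Product: 6 3-[4-(tert-butyldimethylsilyloxy)-3-methoxyphenyl]-1,6-dimethoxy-1,3-dihydroisobenzofuran-5-ol (racemic diastereomer mixture), via hydroxy acetal 5 (not isolated)
Conditions: n-BuLi (2.1 equiv), THF, −78 °C; 2, −78 to −20 °C; AcOH (2.2 equiv); then PPTS (5 mol%), CH2Cl2, 4 Å MS, rt
Reagents that add atoms: none
Why: The phenol is deprotonated first, bromine–lithium exchange next to the chelating acetal gives the aryllithium, which adds 1,2 to aldehyde 2 (C1–C8a bond), and PPTS closes the five-membered cyclic acetal by transacetalisation; both new stereocentres are erased in step 7, so the mixture is used.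

**Step 4**
Reactants: 6 phthalan phenol; 7 tert-butyl bromoacetate
Product: 8 tert-butyl 2-({3-[4-(tert-butyldimethylsilyloxy)-3-methoxyphenyl]-1,6-dimethoxy-1,3-dihydroisobenzofuran-5-yl}oxy)acetate
Conditions: K2CO3, acetone, 50 °C
Reagents that add atoms: none
Why: Williamson ether synthesis on the only free phenol; anhydrous K2CO3 in acetone leaves the aryl silyl ether and the acetal intact.

**Step 5**
Reactants: 8 aryloxyacetate; 2 4-(tert-butyldimethylsilyloxy)-3-methoxybenzaldehyde
Product: 11 tert-butyl (Z)-3-[4-(tert-butyldimethylsilyloxy)-3-methoxyphenyl]-2-({3-[4-(tert-butyldimethylsilyloxy)-3-methoxyphenyl]-1,6-dimethoxy-1,3-dihydroisobenzofuran-5-yl}oxy)prop-2-enoate, via aldol adduct 9 (not isolated), via mesylate 10 (not isolated)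
Conditions: LiN(SiMe3)2 (1.05 equiv), THF, −78 °C; 2; MsCl, −78 to 0 °C; DBU, 0 °C to rt
Reagents that add atoms: none
Why: Ester-enolate aldol addition, in-situ mesylation and E1cB elimination give the thermodynamically preferred (Z)-enol ether (aryl trans to the ester, as in the natural 8-O-4 unit); one equivalent of amide base is consumed by the far more acidic aryloxyacetate, so the phthalan C–H is untouched.

**Step 6**
Reactants: 12 tert-butyl (E)-but-2-enoate
Product: 13 tert-butyl (E)-4-oxobut-2-enoate
Conditions: SeO2 (1.1 equiv), 1,4-dioxane, 100 °C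
Reagents that add atoms: selenium dioxide, O=[Se]=O
Why: Riley allylic oxidation of the γ-methyl group of a crotonate gives the 4-oxo-enoate, the homoenolate precursor.

**Step 7**
Reactants: 11 bis-silyl phthalan acetal; 13 tert-butyl (E)-4-oxobut-2-enoate
Product: 15 tert-butyl (2aS,3R,4R,8bS)-6-{[(Z)-1-(tert-butoxycarbonyl)-2-(4-hydroxy-3-methoxyphenyl)ethenyl]oxy}-4-(4-hydroxy-3-methoxyphenyl)-7-methoxy-2-oxo-2a,3,4,8b-tetrahydro-2H-naphtho[1,2-b]oxete-3-carboxylate, via quinone methide aldehyde 14 (not isolated)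
Conditions: 13 (1.5 equiv), the appropriate enantiomer of cis-2-mesityl-5a,10b-dihydro-4H,6H-indeno[2,1-b][1,2,4]triazolo[4,3-d][1,4]oxazin-2-ium chloride (15 mol%), CsF (1.0 equiv), 18-crown-6 (1.0 equiv), 4 Å MS, THF, −20 °C to rt; aq NH4Cl work-up
Reagents that add atoms: none
Why: Proposed new method: fluoride removes one aryl silyl group and the para-phenoxide expels the benzhydryl ring oxygen (self-immolative 1,6-elimination, eased by the para-methoxy donor of ring A); the hemiacetal anion collapses to the ring A aldehyde and methoxide, which is consumed by the second silyl ether as TBSOMe, giving 14 with no free alkoxide left; the caesium aryloxides deprotonate the triazolium, the carbene turns 13 into its homoenolate, whose ester-bearing β-carbon (C2) adds 1,6 to C1 of 14 under catalyst control of both new centres (the syn-selective open transition state known for such homoenolate additions to β-aryl nitroalkenes maps onto the 1,2-cis, 1R,2R relationship); the azolium enol (C3) then closes ring B by intramolecular aldol addition to the unveiled aldehyde and the alkoxide acylates the acyl azolium to the β-lactone, releasing the carbene; the closest known reaction types are carbene-catalysed homoenolate Michael/aldol/lactonisation annulations of 4-oxo-enoates with enones and fluoride-triggered quinone methide generation in carbene homoenolate annulations.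

**Step 8**
Reactants: 15 tricyclic β-lactone
Product: 16 (1R,2R)-7-{[(Z)-1-carboxy-2-(4-hydroxy-3-methoxyphenyl)ethenyl]oxy}-1-(4-hydroxy-3-methoxyphenyl)-6-methoxy-1,2-dihydronaphthalene-2,3-dicarboxylic acid
Conditions: CF3CO2H/CH2Cl2/H2O (10:10:1), 0 to 35 °C
Reagents that add atoms: none
Why: Acidolysis removes both tert-butyl esters and ionises the benzylic C–O bond of the β-lactone (cation stabilised by the para oxygen of ring A); E1 loss of the C3 proton, as in acid dehydration of β-aryl-β-hydroxy acids, gives the conjugated C3=C4 acid, and because the medium is acidic throughout, the cis C1/C2 configuration from step 7 is retained and the enol ether is untouched.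

**Compound list**
1 | vanillin (4-hydroxy-3-methoxybenzaldehyde) | COc1cc(C=O)ccc1O | starting material
2 | 4-(tert-butyldimethylsilyloxy)-3-methoxybenzaldehyde | COc1cc(C=O)ccc1O[Si](C)(C)C(C)(C)C | intermediate
3 | 6-bromovanillin (2-bromo-4-hydroxy-5-methoxybenzaldehyde) | COc1cc(C=O)c(Br)cc1O | starting material
4 | 5-bromo-4-(dimethoxymethyl)-2-methoxyphenol | COc1cc(C(OC)OC)c(Br)cc1O | intermediate
5 | [2-(dimethoxymethyl)-5-hydroxy-4-methoxyphenyl][4-(tert-butyldimethylsilyloxy)-3-methoxyphenyl]methanol (racemic) | COc1cc(C(OC)OC)c(C(O)c2ccc(O[Si](C)(C)C(C)(C)C)c(OC)c2)cc1O | intermediate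
6 | 3-[4-(tert-butyldimethylsilyloxy)-3-methoxyphenyl]-1,6-dimethoxy-1,3-dihydroisobenzofuran-5-ol (racemic, cis/trans mixture) | COC1OC(c2ccc(O[Si](C)(C)C(C)(C)C)c(OC)c2)c2cc(O)c(OC)cc21 | intermediate
7 | tert-butyl bromoacetate | CC(C)(C)OC(=O)CBr | starting material
8 | tert-butyl 2-({3-[4-(tert-butyldimethylsilyloxy)-3-methoxyphenyl]-1,6-dimethoxy-1,3-dihydroisobenzofuran-5-yl}oxy)acetate | COC1OC(c2ccc(O[Si](C)(C)C(C)(C)C)c(OC)c2)c2cc(OCC(=O)OC(C)(C)C)c(OC)cc21 | intermediate
9 | tert-butyl 3-hydroxy-3-[4-(tert-butyldimethylsilyloxy)-3-methoxyphenyl]-2-(phthalan-5-yloxy)propanoate (aldol adduct, mixture) | COC1OC(c2ccc(O[Si](C)(C)C(C)(C)C)c(OC)c2)c2cc(OC(C(O)c3ccc(O[Si](C)(C)C(C)(C)C)c(OC)c3)C(=O)OC(C)(C)C)c(OC)cc21 | intermediate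
10 | methanesulfonate of 9 (mixture) | COC1OC(c2ccc(O[Si](C)(C)C(C)(C)C)c(OC)c2)c2cc(OC(C(OS(C)(=O)=O)c3ccc(O[Si](C)(C)C(C)(C)C)c(OC)c3)C(=O)OC(C)(C)C)c(OC)cc21 | intermediate
11 | tert-butyl (Z)-3-[4-(tert-butyldimethylsilyloxy)-3-methoxyphenyl]-2-({3-[4-(tert-butyldimethylsilyloxy)-3-methoxyphenyl]-1,6-dimethoxy-1,3-dihydroisobenzofuran-5-yl}oxy)prop-2-enoate | COC1OC(c2ccc(O[Si](C)(C)C(C)(C)C)c(OC)c2)c2cc(O/C(=C\c3ccc(O[Si](C)(C)C(C)(C)C)c(OC)c3)C(=O)OC(C)(C)C)c(OC)cc21 | intermediate
12 | tert-butyl (E)-but-2-enoate (tert-butyl crotonate) | C/C=C/C(=O)OC(C)(C)C | starting material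
13 | tert-butyl (E)-4-oxobut-2-enoate | O=C/C=C/C(=O)OC(C)(C)C | intermediate
14 | tert-butyl (Z)-2-{4-formyl-2-methoxy-5-[(3-methoxy-4-oxocyclohexa-2,5-dien-1-ylidene)methyl]phenoxy}-3-(4-hydroxy-3-methoxyphenyl)prop-2-enoate | COC1=CC(=Cc2cc(O/C(=C\c3ccc(O)c(OC)c3)C(=O)OC(C)(C)C)c(OC)cc2C=O)C=CC1=O | intermediate
15 | tert-butyl (2aS,3R,4R,8bS)-6-{[(Z)-1-(tert-butoxycarbonyl)-2-(4-hydroxy-3-methoxyphenyl)ethenyl]oxy}-4-(4-hydroxy-3-methoxyphenyl)-7-methoxy-2-oxo-2a,3,4,8b-tetrahydro-2H-naphtho[1,2-b]oxete-3-carboxylate | O=C1O[C@@H]2c3cc(OC)c(O/C(=C\c4ccc(O)c(OC)c4)C(=O)OC(C)(C)C)cc3[C@@H](c3ccc(O)c(OC)c3)[C@@H](C(=O)OC(C)(C)C)[C@H]12 | intermediate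
16 | (1R,2R)-7-{[(Z)-1-carboxy-2-(4-hydroxy-3-methoxyphenyl)ethenyl]oxy}-1-(4-hydroxy-3-methoxyphenyl)-6-methoxy-1,2-dihydronaphthalene-2,3-dicarboxylic acid | COc1cc(/C=C(\Oc2cc3c(cc2OC)C=C(C(=O)O)[C@H](C(=O)O)[C@@H]3c2ccc(O)c(OC)c2)C(=O)O)ccc1O | target

**Total step count:** 8.
**Longest linear sequence:** 6 steps (3 → 4 → 6 → 8 → 11 → 15 → 16).

**Steps most likely to fail, with fallbacks**

Step 7. The cascade relies on three untested things at once. The methoxide set free on unveiling 14 must be fully scavenged as TBSOMe, since otherwise it can open the lactone or intercept the acyl azolium as a methyl ester. The carbene must deliver the cis 1,2-relationship and a useful enantiomeric excess, which rests on analogy only. The aldol/lactonisation must outrun intermolecular acylation of the aryloxides. The fallback redesigns the electrophile precursor so that a carboxylate, not an alkoxide, is expelled. It sets out from 11: PPTS in wet acetone hydrolyses the methyl acetal to the lactol F1, and Ac2O/pyridine/4-(dimethylamino)pyridine gives the lactol acetate F2. With CsF (2.1 equiv), 18-crown-6, the same triazolium salt and 13, both silyl ethers fall and the hemiacetal anion collapses with loss of acetate, which is neither basic nor nucleophilic enough to interfere. The same homoenolate addition/aldol/lactonisation then returns to 15. This fallback does not address a wrong stereochemical outcome.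

Step 8. The β-lactone C–O bond may ionise too slowly in CF3CO2H, or the cation may be diverted. The fallback changes the ionising group and sets out from 15: 2-(trimethylsilyl)ethanol with catalytic 4-(dimethylamino)pyridine in CH2Cl2 opens the lactone at the acyl carbon to the hydroxy diester F3, with C2 untouched because its proton is an ordinary ester α-proton at this stage. The free benzylic hydroxyl of F3 ionises far more readily, and the same CF3CO2H treatment cleaves all three esters, dehydrates by E1 and comes back at 16.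

Step 3. The lithium phenoxide may slow the bromine–lithium exchange or make the dianion insoluble. The fallback replaces the organolithium by a boron nucleophile and sets out from 4: Miyaura borylation (B2pin2, Pd(dppf)Cl2, KOAc, 1,4-dioxane, 90 °C) gives the arylboronate F4. Rhodium-catalysed 1,2-addition of F4 to aldehyde 2 ([Rh(cod)Cl]2, K3PO4, 1,4-dioxane/H2O, 60 °C) returns to hydroxy acetal 5, which is closed to 6 with PPTS as in step 3.

**Further compounds**
F1 | step 7 | tert-butyl (Z)-3-[4-(tert-butyldimethylsilyloxy)-3-methoxyphenyl]-2-({3-[4-(tert-butyldimethylsilyloxy)-3-methoxyphenyl]-1-hydroxy-6-methoxy-1,3-dihydroisobenzofuran-5-yl}oxy)prop-2-enoate | OC1OC(c2ccc(O[Si](C)(C)C(C)(C)C)c(OC)c2)c2cc(O/C(=C\c3ccc(O[Si](C)(C)C(C)(C)C)c(OC)c3)C(=O)OC(C)(C)C)c(OC)cc21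
F2 | step 7 | tert-butyl (Z)-2-({1-acetoxy-3-[4-(tert-butyldimethylsilyloxy)-3-methoxyphenyl]-6-methoxy-1,3-dihydroisobenzofuran-5-yl}oxy)-3-[4-(tert-butyldimethylsilyloxy)-3-methoxyphenyl]prop-2-enoate | CC(=O)OC1OC(c2ccc(O[Si](C)(C)C(C)(C)C)c(OC)c2)c2cc(O/C(=C\c3ccc(O[Si](C)(C)C(C)(C)C)c(OC)c3)C(=O)OC(C)(C)C)c(OC)cc21
F3 | step 8 | 2-tert-butyl 3-[2-(trimethylsilyl)ethyl] (1R,2R,3S,4S)-7-{[(Z)-1-(tert-butoxycarbonyl)-2-(4-hydroxy-3-methoxyphenyl)ethenyl]oxy}-4-hydroxy-1-(4-hydroxy-3-methoxyphenyl)-6-methoxy-1,2,3,4-tetrahydronaphthalene-2,3-dicarboxylate | C[Si](C)(C)CCOC(=O)[C@@H]1[C@H](O)c2cc(OC)c(O/C(=C\c3ccc(O)c(OC)c3)C(=O)OC(C)(C)C)cc2[C@@H](c2ccc(O)c(OC)c2)[C@H]1C(=O)OC(C)(C)C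
F4 | step 3 | 4-(dimethoxymethyl)-2-methoxy-5-(4,4,5,5-tetramethyl-1,3,2-dioxaborolan-2-yl)phenol | COc1cc(C(OC)OC)c(B2OC(C)(C)C(C)(C)O2)cc1O
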